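A direct plan would make ring A as the salicylaldehyde A1 (MOM ethers on the 3- and 4-oxygens) and ring B as the α-chloroketone A2.
It would join them by Williamson etherification to the keto aldehyde A3, close ring C at C3–C4 by an NHC-catalysed intramolecular benzoin reaction to the 3-hydroxychroman-4-one A4, and finish with acid (MOM removal and dehydration).
Weak step, the run-up to A1: a catechol aldehyde would be protected, its formyl group cut out by Baeyer–Villiger oxidation and a formyl group put back on the next carbon, three operations that add nothing to the skeleton.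
Weak step, the final dehydration of A4: the tertiary carbinol sits α to the C4 carbonyl, so ionisation is disfavoured and α-ketol rearrangement can compete, in the same pot in which three MOM groups fall and an air-sensitive catechol is set free.
Weak step, the chloromethyllithium homologation of a benzoate to A2: a cryogenic carbenoid addition that must stop at single addition, followed by an etherification that must be held back from Rap–Stoermer closure to a 2-aroylbenzofuran.

**Retrosynthetic overview**
Disconnections: 14 ⇒ O1–C2 (acetal closure) ⇒ acetal 11 ⇒ C3–C1' (oxidative 1,2-shift of ring B from C2 to C3, key step) ⇒ chalcone 9 ⇒ C2–C3 (aldol) ⇒ ring A ketone 5 + ring B aldehyde 7.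
Feature used: ring B stands on C3 of pyranone ring C, next to the C4 carbonyl, and its C1' is para to the 4'-OMe group. C1' is therefore brought in on C2 as a plain benzaldehyde and moved to C3 by trivalent thallium, which joins the enolate carbon C3 to an electron-rich aryl carbon (two carbons of like polarity) and turns a 1,3-diarylpropane skeleton into a 1,2-diarylpropane skeleton.
Ring order: rings A and B enter as arenes, the C3–aryl bond is set on the open chain, and ring C closes last at O1–C2 (not at C3–C4) from a carbon already at the aldehyde oxidation level, so there is no carbinol to dehydrate.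
Ring A: one Dakin oxidation on the unprotected catechol aldehyde sets the fourth oxygen and the next step already forms a skeletal C–C bond; no formyl group is removed and put back, and no carbenoid or α-haloketone is needed.

Key step: step 6

Assumption: aldehydes 1 and 6 are taken as commercial. The target is achiral, so the stereocentres formed on the way are racemic and need no control.

Step 1
Reactants: 1 2,3-dihydroxy-4-methoxybenzaldehyde
Product: 3 4-methoxybenzene-1,2,3-triol, via aryl formate 2 (not isolated)
Conditions: 30% aq. H2O2 (1.3 equiv), B(OH)3 (3 equiv), conc. H2SO4 (cat.), THF, rt, N2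
Reagents that add atoms: hydrogen peroxide, OO
Why: Dakin oxidation (Baeyer–Villiger-type aryl migration in the peroxide adduct of the aldehyde), favoured because the migrating ring carbon has OH ortho and OMe para, with hydrolysis of aryl formate 2 in the same acidic medium; the boric acid variant avoids alkaline peroxide, which would degrade the pyrogallol-type product.

Step 2
Reactants: 3 4-methoxybenzene-1,2,3-triol
Product: 4 1-(2,3,4-trihydroxy-5-methoxyphenyl)ethan-1-one
Conditions: AcOH (1.5 equiv), BF3·OEt2 (as medium), 85 °C, N2; then aq. NaOAc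
Reagents that add atoms: acetic acid, CC(=O)O
Why: Friedel–Crafts C-acylation of the phenol in BF3 etherate (Nencki-type, by way of the aryl acetate and a Fries shift), which should place the acetyl group on C6, ortho to the 1-OH and para to the 3-OH, because only there is the ketone chelated by a neighbouring hydroxyl, while the other free carbon lies next to the methoxy group.

Step 3
Reactants: 4 1-(2,3,4-trihydroxy-5-methoxyphenyl)ethan-1-one
Product: 5 1-[2,3,4-tris(benzyloxy)-5-methoxyphenyl]ethan-1-one
Conditions: BnBr (3.6 equiv), K2CO3 (5 equiv), KI (cat.), DMF, 70 °C, N2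
Reagents that add atoms: benzyl bromide, BrCc1ccccc1
Why: Williamson ether synthesis (SN2 of the three phenoxides on benzyl bromide), pushed with heat and excess base so that the hydrogen-bonded 2-OH is alkylated too and no free p-methoxyphenol is left for the oxidant of step 6.

Step 4
Reactants: 6 3-hydroxy-4,5-dimethoxybenzaldehyde
Product: 7 3-(benzyloxy)-4,5-dimethoxybenzaldehyde
Conditions: BnBr (1.1 equiv), K2CO3 (1.5 equiv), DMF, rt
Reagents that add atoms: benzyl bromide, BrCc1ccccc1
Why: Williamson ether synthesis on the single phenol, which protects it from the oxidant of step 6 with a group that falls together with the ring A benzyl ethers in step 7.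

Step 5
Reactants: 5 1-[2,3,4-tris(benzyloxy)-5-methoxyphenyl]ethan-1-one; 7 3-(benzyloxy)-4,5-dimethoxybenzaldehyde
Product: 9 (E)-3-[3-(benzyloxy)-4,5-dimethoxyphenyl]-1-[2,3,4-tris(benzyloxy)-5-methoxyphenyl]prop-2-en-1-one, via aldol adduct 8 (not isolated)
Conditions: 50% aq. KOH (3 equiv), EtOH–THF, rt
Reagents that add atoms: none
Why: Claisen–Schmidt condensation (crossed aldol of the methyl ketone enolate with the non-enolisable aldehyde, then E1cB loss of water from aldol 8), which gives the conjugated E-enone under thermodynamic control and tolerates the benzyl ethers.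

Step 6
Reactants: 9 (E)-3-[3-(benzyloxy)-4,5-dimethoxyphenyl]-1-[2,3,4-tris(benzyloxy)-5-methoxyphenyl]prop-2-en-1-one
Product: 11 2-[3-(benzyloxy)-4,5-dimethoxyphenyl]-3,3-dimethoxy-1-[2,3,4-tris(benzyloxy)-5-methoxyphenyl]propan-1-one (racemic), via oxythallation adduct 10 (not isolated)
Conditions: Tl(NO3)3·3H2O (trivalent thallium, 1.1 equiv), MeOH–CH2Cl2 (3:1), rt, dark; then aq. NaHCO3
Reagents that add atoms: methanol, CO
Why: Trivalent thallium adds as an electrophile to the enone C=C bond together with methanol (oxythallation: thallium on C-α, methoxide on the benzylic C-β) to give adduct 10; the C–Tl bond then ionises with reduction to monovalent thallium, an exceptional leaving group, while ring B shifts from C-β to C-α through a phenonium ion, and the methoxy-stabilised cation left at C-β is trapped by methanol as the dimethyl acetal. The closest known reaction type is the thallium trinitrate-mediated oxidative rearrangement of chalcones to 1,2-diaryl-3,3-dimethoxypropan-1-ones, the laboratory counterpart of the aryl shift of isoflavone biosynthesis. No ring is closed in this step: it forms the C3–C1' bond, breaks the C2–C1' bond and leaves C2 at the aldehyde oxidation level, so that ring C can close afterwards at O1–C2 by simple acetal exchange. The one new stereocentre (C-α, the future C3) is formed racemic and is flattened in step 7. The step needs migration of ring B and not of the aroyl ring, and survival of both electron-rich rings: the 4'-OMe group para to the migrating carbon and the benzylic character of C-β fix the direction of addition and the migrating group, the benzyl ethers leave no free phenol (in particular no p-methoxyphenol on ring A) for the oxidant, ring A is deactivated by its acyl group, and plain methanol without orthoformate or strong acid keeps the ketone from forming a ketal, which would open the competing aroyl-migration path to an ester.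

Step 7
Reactants: 11 2-[3-(benzyloxy)-4,5-dimethoxyphenyl]-3,3-dimethoxy-1-[2,3,4-tris(benzyloxy)-5-methoxyphenyl]propan-1-one
Product: 14 7,8-dihydroxy-3-(3-hydroxy-4,5-dimethoxyphenyl)-6-methoxy-4H-chromen-4-one, via tetraphenol acetal 12 (not isolated), via 2-methoxyisoflavanone 13 (not isolated)
Conditions: H2 (1 atm), 10% Pd/C, EtOAc–MeOH, rt; filter under N2; then conc. HCl (cat.), MeOH, 60 °C, N2
Reagents that add atoms: none
Why: Hydrogenolysis of the four benzyl ethers over Pd/C frees the 2'-OH, which under acid attacks the oxocarbenium ion formed from the dimethyl acetal (acetal exchange, 6-exo closure of ring C at O1–C2), and the 2-methoxyisoflavanone then loses methanol by acid-catalysed β-elimination to the conjugated γ-pyrone, which erases the C3 stereocentre.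

**Compound list**
1 | 2,3-dihydroxy-4-methoxybenzaldehyde | O=Cc1ccc(OC)c(O)c1O | starting material
2 | 2,3-dihydroxy-4-methoxyphenyl formate | O=COc1ccc(OC)c(O)c1O | intermediate (not isolated)
3 | 4-methoxybenzene-1,2,3-triol | COc1ccc(O)c(O)c1O | intermediate
4 | 1-(2,3,4-trihydroxy-5-methoxyphenyl)ethan-1-one | CC(=O)c1cc(OC)c(O)c(O)c1O | intermediate
5 | 1-[2,3,4-tris(benzyloxy)-5-methoxyphenyl]ethan-1-one | CC(=O)c1cc(OC)c(OCc2ccccc2)c(OCc2ccccc2)c1OCc1ccccc1 | intermediate
6 | 3-hydroxy-4,5-dimethoxybenzaldehyde | O=Cc1cc(O)c(OC)c(OC)c1 | starting material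
7 | 3-(benzyloxy)-4,5-dimethoxybenzaldehyde | O=Cc1cc(OCc2ccccc2)c(OC)c(OC)c1 | intermediate
8 | 3-[3-(benzyloxy)-4,5-dimethoxyphenyl]-3-hydroxy-1-[2,3,4-tris(benzyloxy)-5-methoxyphenyl]propan-1-one (racemic) | O=C(CC(O)c1cc(OCc2ccccc2)c(OC)c(OC)c1)c1cc(OC)c(OCc2ccccc2)c(OCc2ccccc2)c1OCc1ccccc1 | intermediate (not isolated)
9 | (E)-3-[3-(benzyloxy)-4,5-dimethoxyphenyl]-1-[2,3,4-tris(benzyloxy)-5-methoxyphenyl]prop-2-en-1-one | O=C(/C=C/c1cc(OCc2ccccc2)c(OC)c(OC)c1)c1cc(OC)c(OCc2ccccc2)c(OCc2ccccc2)c1OCc1ccccc1 | intermediate
10 | {1-[3-(benzyloxy)-4,5-dimethoxyphenyl]-1-methoxy-3-oxo-3-[2,3,4-tris(benzyloxy)-5-methoxyphenyl]propan-2-yl}thallium dinitrate (racemic; the two transient stereocentres are of no consequence and are not specified) | COC(c1cc(OCc2ccccc2)c(OC)c(OC)c1)C([Tl](O[N+](=O)[O-])O[N+](=O)[O-])C(=O)c1cc(OC)c(OCc2ccccc2)c(OCc2ccccc2)c1OCc1ccccc1 | intermediate (not isolated)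
11 | 2-[3-(benzyloxy)-4,5-dimethoxyphenyl]-3,3-dimethoxy-1-[2,3,4-tris(benzyloxy)-5-methoxyphenyl]propan-1-one (racemic) | COC(OC)C(c1cc(OCc2ccccc2)c(OC)c(OC)c1)C(=O)c1cc(OC)c(OCc2ccccc2)c(OCc2ccccc2)c1OCc1ccccc1 | intermediate
12 | 2-(3-hydroxy-4,5-dimethoxyphenyl)-3,3-dimethoxy-1-(2,3,4-trihydroxy-5-methoxyphenyl)propan-1-one (racemic) | COC(OC)C(c1cc(O)c(OC)c(OC)c1)C(=O)c1cc(OC)c(O)c(O)c1O | intermediate (not isolated)
13 | 7,8-dihydroxy-3-(3-hydroxy-4,5-dimethoxyphenyl)-2,6-dimethoxy-2,3-dihydro-4H-chromen-4-one (racemic, mixture of diastereomers) | COC1Oc2c(O)c(O)c(OC)cc2C(=O)C1c1cc(O)c(OC)c(OC)c1 | intermediate (not isolated)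
14 | 7,8-dihydroxy-3-(3-hydroxy-4,5-dimethoxyphenyl)-6-methoxy-4H-chromen-4-one | COc1cc2c(=O)c(-c3cc(O)c(OC)c(OC)c3)coc2c(O)c1O | target

Total step count: 7. Longest linear sequence: 6 steps (steps 1, 2, 3, 5, 6, 7).

**Steps most likely to fail**

Step 6 (key step). The oxidant may attack the electron-rich rings or oxidise the acetal further, or ring B may migrate slowly because its 4'-OMe group is twisted out of conjugation by its two neighbours. The fallback sets out from chalcone 9 and comes back to the route at target 14. Weitz–Scheffer epoxidation of 9 (30% H2O2, NaOH, MeOH–THF, 0 °C) should give the trans epoxide [3-[3-(benzyloxy)-4,5-dimethoxyphenyl]oxiran-2-yl][2,3,4-tris(benzyloxy)-5-methoxyphenyl]methanone F1. BF3·OEt2 (CH2Cl2, 0 °C) should open F1 at the benzylic carbon with 1,2-shift of the aroyl group (Meinwald-type rearrangement) to the β-keto aldehyde 2-[3-(benzyloxy)-4,5-dimethoxyphenyl]-3-oxo-3-[2,3,4-tris(benzyloxy)-5-methoxyphenyl]propanal F2, which has the same 1,2-diaryl skeleton and needs no heavy-metal oxidant. Hydrogenolysis of F2 (H2, Pd/C, EtOAc–MeOH) should free the 2'-OH, which closes on the aldehyde to 2,7,8-trihydroxy-3-(3-hydroxy-4,5-dimethoxyphenyl)-6-methoxy-2,3-dihydro-4H-chromen-4-one F3, and HCl in MeOH should dehydrate F3 to 14.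

Step 2. The acyl group may enter at the ring carbon next to the methoxy group, or the triol may be oxidised by air before it reacts. The fallback does not branch from a numbered compound: it replaces starting material 1 (and compounds 3 and 4) by commercial 1-(2,3,4-trihydroxyphenyl)ethan-1-one F4 and comes back to the route at compound 5. Benzylation (BnBr, K2CO3, DMF, 70 °C) should give 1-[2,3,4-tris(benzyloxy)phenyl]ethan-1-one F5. Ring bromination (NBS, MeCN, rt), para to the 2-benzyloxy group and meta to the acetyl group, should give 1-[2,3,4-tris(benzyloxy)-5-bromophenyl]ethan-1-one F6. Palladium-catalysed C–O coupling with methanol (Pd2(dba)3 (zerovalent palladium), tBuBrettPhos, Cs2CO3, MeOH–toluene, 70 °C) should then give 5. Here the acetyl group is in place from the start and the methoxy oxygen comes last, so the regiochemical question of step 2 does not arise.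

Step 7. The aryl ketone may be over-reduced during the fourfold hydrogenolysis, the freed pyrogallol unit may be oxidised by air before the ring closes, or acid may split off the acetal carbon instead of closing the ring. The fallback sets out from acetal 11 and comes back at target 14, with ring closure before deprotection. MgBr2·OEt2 (toluene–Et2O, 60 °C) should cleave only the carbonyl-chelated 2'-benzyl ether to give 1-[3,4-bis(benzyloxy)-2-hydroxy-5-methoxyphenyl]-2-[3-(benzyloxy)-4,5-dimethoxyphenyl]-3,3-dimethoxypropan-1-one F7. TsOH (cat., toluene, 60 °C) should close ring C with loss of methanol to the stable, purifiable 7,8-bis(benzyloxy)-3-[3-(benzyloxy)-4,5-dimethoxyphenyl]-6-methoxy-4H-chromen-4-one F8. BCl3 with pentamethylbenzene as benzyl cation scavenger (CH2Cl2, −78 °C) should then remove the three benzyl ethers without hydrogen and give 14.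

**Further compounds**
F1 | step 6 | [3-[3-(benzyloxy)-4,5-dimethoxyphenyl]oxiran-2-yl][2,3,4-tris(benzyloxy)-5-methoxyphenyl]methanone (racemic trans; one enantiomer drawn) | O=C(c1cc(OC)c(OCc2ccccc2)c(OCc2ccccc2)c1OCc1ccccc1)[C@@H]1O[C@H]1c1cc(OCc2ccccc2)c(OC)c(OC)c1
F2 | step 6 | 2-[3-(benzyloxy)-4,5-dimethoxyphenyl]-3-oxo-3-[2,3,4-tris(benzyloxy)-5-methoxyphenyl]propanal (racemic) | O=CC(c1cc(OCc2ccccc2)c(OC)c(OC)c1)C(=O)c1cc(OC)c(OCc2ccccc2)c(OCc2ccccc2)c1OCc1ccccc1
F3 | step 6 | 2,7,8-trihydroxy-3-(3-hydroxy-4,5-dimethoxyphenyl)-6-methoxy-2,3-dihydro-4H-chromen-4-one (racemic, mixture of diastereomers) | OC1Oc2c(O)c(O)c(OC)cc2C(=O)C1c1cc(O)c(OC)c(OC)c1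
F4 | step 2 | 1-(2,3,4-trihydroxyphenyl)ethan-1-one | CC(=O)c1ccc(O)c(O)c1O
F5 | step 2 | 1-[2,3,4-tris(benzyloxy)phenyl]ethan-1-one | CC(=O)c1ccc(OCc2ccccc2)c(OCc2ccccc2)c1OCc1ccccc1
F6 | step 2 | 1-[2,3,4-tris(benzyloxy)-5-bromophenyl]ethan-1-one | CC(=O)c1cc(Br)c(OCc2ccccc2)c(OCc2ccccc2)c1OCc1ccccc1
F7 | step 7 | 1-[3,4-bis(benzyloxy)-2-hydroxy-5-methoxyphenyl]-2-[3-(benzyloxy)-4,5-dimethoxyphenyl]-3,3-dimethoxypropan-1-one (racemic) | COC(OC)C(c1cc(OCc2ccccc2)c(OC)c(OC)c1)C(=O)c1cc(OC)c(OCc2ccccc2)c(OCc2ccccc2)c1O
F8 | step 7 | 7,8-bis(benzyloxy)-3-[3-(benzyloxy)-4,5-dimethoxyphenyl]-6-methoxy-4H-chromen-4-one | COc1cc2c(=O)c(-c3cc(OCc4ccccc4)c(OC)c(OC)c3)coc2c(OCc2ccccc2)c1OCc1ccccc1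
A1 | direct plan | 2-hydroxy-5-methoxy-3,4-bis(methoxymethoxy)benzaldehyde | O=Cc1cc(OC)c(OCOC)c(OCOC)c1O
A2 | direct plan | 2-chloro-1-[3,4-dimethoxy-5-(methoxymethoxy)phenyl]ethan-1-one | O=C(CCl)c1cc(OCOC)c(OC)c(OC)c1
A3 | direct plan | 2-{2-[3,4-dimethoxy-5-(methoxymethoxy)phenyl]-2-oxoethoxy}-5-methoxy-3,4-bis(methoxymethoxy)benzaldehyde | O=Cc1cc(OC)c(OCOC)c(OCOC)c1OCC(=O)c1cc(OCOC)c(OC)c(OC)c1
A4 | direct plan | 3-[3,4-dimethoxy-5-(methoxymethoxy)phenyl]-3-hydroxy-6-methoxy-7,8-bis(methoxymethoxy)-2,3-dihydro-4H-chromen-4-one (racemic) | O=C1c2cc(OC)c(OCOC)c(OCOC)c2OCC1(O)c1cc(OCOC)c(OC)c(OC)c1
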